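**Strategy**

- Cuts, in retrosynthetic order: (a) the biaryl bond between lignan C5 and carbon B5 of the flavanonol B ring (Suzuki-Miyaura); (b) both benzylic ether bonds of the furofuran, C7-O9' and C7'-O9, together (oxidative double cyclisation of a dibenzylbutanediol); (c) the C8-C8' bond (oxidative homocoupling of a chiral imide enolate).
- Forward order: C8-C8' is made first, then both tetrahydrofuran rings of the 3,7-dioxabicyclo[3.3.0]octane close in one operation, and the biaryl bond is formed last; the chromanone with rings A, B and C is bought intact as (2R,3R)-taxifolin.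
- Enabling feature: in the dioxabicyclooctane each benzylic carbon (C7, C7') carries its ring oxygen para to a free phenolic OH, so each of these C-O bonds is the adduct of a primary alcohol and a p-quinone methide. Apart from the biaryl bond the core is twofold symmetric, and that bond sits at C5, ortho to the phenol, where a bromine can block phenoxyl coupling, act as coupling handle and finally be exchanged for H.
- Stereochemistry: C8 and C8' (R,R) come from an (S)-4-benzyloxazolidinone auxiliary; C7 and C7' (S,S) are relayed from them in the ring closure; C2 and C3 of the flavanonol come with taxifolin; the biaryl axis has only two ortho oxygens and is not a stereoelement.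

Key step: step 7

Remark on numbering: lignan atoms are C1-C9 and C1'-C9'; chromanone atoms are named as such (chromanone C2, C3, C4, 3-O, 5-O, 7-O); ring-B carbons are B1-B6 (B1 bonded to chromanone C2, B3 and B4 oxygenated, B5 the biaryl carbon).

Remark on the chemistry (assumption): the orthoformate carbon is a stereocentre that is removed in the last step; all orthoformate-bearing compounds are expected as mixtures of two epimers at that carbon and are drawn with it undefined.

**Step 1**
Reactants: 1 5-bromovanillin (3-bromo-4-hydroxy-5-methoxybenzaldehyde)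
Product: 4 3-(3-bromo-4-hydroxy-5-methoxyphenyl)propanoic acid, via arylidene Meldrum's acid 2 (not isolated), via benzyl Meldrum's acid 3 (not isolated)
Conditions: Meldrum's acid (1.05 equiv), HCO2H/Et3N (5:2), 95-100 °C; aq. HCl work-up
Reagents that add atoms: Meldrum's acid (2,2-dimethyl-1,3-dioxane-4,6-dione), CC1(C)OC(=O)CC(=O)O1
Why: Reductive Knoevenagel condensation: the arylidene Meldrum's acid should accept hydride from formate at its electrophilic benzylic carbon and the reduced adduct should lose acetone and CO2 on heating, a metal-free sequence that leaves the aryl C-Br bond alone.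

**Step 2**
Reactants: 4 3-(3-bromo-4-hydroxy-5-methoxyphenyl)propanoic acid
Product: 6 3-[3-bromo-4-(tert-butyldimethylsilyloxy)-5-methoxyphenyl]propanoic acid, via silyl ester 5 (not isolated)
Conditions: TBSCl (2.4 equiv), imidazole, DMF, rt; then AcOH/THF/H2O, rt
Reagents that add atoms: tert-butyldimethylsilyl chloride (TBSCl), CC(C)(C)[Si](C)(C)Cl
Why: Imidazole-promoted silylation covers phenol and acid alike, and only the far more labile silyl ester should be hydrolysed by dilute aqueous acetic acid.

**Step 3**
Reactants: 6 3-[3-bromo-4-(tert-butyldimethylsilyloxy)-5-methoxyphenyl]propanoic acid; 7 (S)-4-benzyl-2-oxazolidinone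
Product: 9 (S)-4-benzyl-3-{3-[3-bromo-4-(tert-butyldimethylsilyloxy)-5-methoxyphenyl]propanoyl}-2-oxazolidinone, via pivalic mixed anhydride 8 (not isolated)
Conditions: PivCl, Et3N, THF, -20 °C; then 7, LiCl, -20 °C to rt
Reagents that add atoms: none
Why: N-acylation of an oxazolidinone through the pivalic mixed anhydride with LiCl activation, in which the nucleophile attacks the unhindered acyl carbon and the aryl silyl ether is not disturbed.

**Step 4**
Reactants: 9 (S)-4-benzyl-3-{3-[3-bromo-4-(tert-butyldimethylsilyloxy)-5-methoxyphenyl]propanoyl}-2-oxazolidinone (two molecules)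
Product: 11 (2R,3R)-2,3-bis[3-bromo-4-(tert-butyldimethylsilyloxy)-5-methoxybenzyl]succinic bis-imide of (S)-4-benzyl-2-oxazolidinone, via lithium Z-enolate 10 (not isolated)
Conditions: LDA (LiN(i-Pr)2, 1.1 equiv), THF, -78 °C; then anhydrous CuCl2 (1.2 equiv), -78 to 0 °C
Reagents that add atoms: none
Why: Oxidative enolate homocoupling of a chiral N-acyloxazolidinone: the chelated Z-enolate is oxidised by divalent copper and each half should form the C8-C8' bond on the face away from the benzyl group of the (S)-auxiliary, the facial sense of alkylation of such enolates, which sets both new centres R.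

**Step 5**
Reactants: 11 (2R,3R)-bis-imide
Product: 12 (2R,3R)-2,3-bis[3-bromo-4-(tert-butyldimethylsilyloxy)-5-methoxybenzyl]butane-1,4-diol
Conditions: LiBH4 (5 equiv), H2O (2 equiv), THF/Et2O, 0 °C to rt
Reagents that add atoms: none
Why: Reductive cleavage of N-acyloxazolidinones by LiBH4 at the exocyclic carbonyl should give both primary alcohols and return the auxiliary without touching C8, C8', the C-Br bonds or the silyl ethers.

**Step 6**
Reactants: 12 (2R,3R)-bis(silyl ether) diol
Product: 13 (8R,8'R)-5,5'-dibromosecoisolariciresinol, i.e. (2R,3R)-2,3-bis(3-bromo-4-hydroxy-5-methoxybenzyl)butane-1,4-diol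
Conditions: TBAF (Bu4NF)/AcOH (1:1, 2.5 equiv), THF, 0 °C
Reagents that add atoms: none
Why: Fluoride cleavage of aryl silyl ethers, buffered with acetic acid so that the bromophenols are released in neutral form.

**Step 7**
Reactants: 13 (8R,8'R)-5,5'-dibromosecoisolariciresinol
Product: 17 (+)-(7S,7'S,8R,8'R)-5,5'-dibromopinoresinol, via quinone methide 14 (not isolated), via 5,5'-dibromolariciresinol 15 (not isolated), via quinone methide 16 (not isolated)
Conditions: Ag2O (2.1 equiv, in portions), dry CH2Cl2/acetone, high dilution, rt, dark; filtration through Celite as soon as 15 is consumed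
Reagents that add atoms: none
Why: Proposed new method: each 2-bromo-6-methoxy-4-alkylphenol unit of 13 should be oxidised by Ag2O (two electrons and two protons, the phenoxyl having no free ortho or para carbon at which to couple) to a p-quinone methide at C7, to which the C9' hydroxyl adds in a 5-exo-trig oxa-conjugate addition that restores the phenol and closes the first tetrahydrofuran (15); the same events at the other aryl ring (16) let the C9 hydroxyl add to C7' in a second 5-exo-trig closure that completes the cis-fused 3,7-dioxabicyclo[3.3.0]octane. The closest known reaction types are the oxidation of 2,6-disubstituted 4-alkylphenols to quinone methides that are trapped by an internal alcohol, the cyclisation of benzylic-hydroxylated dibenzylbutanediols to 7,9'-epoxylignans, and the collapse of the same bis-quinone methide array in the oxidative beta-beta dimerisation of 5-halogenated coniferyl alcohols; new is the entry by double dehydrogenation of a saturated dibenzylbutanediol. C7 is controlled by C8 and C7' by C8': in each closure the aryl group should end up trans to the neighbouring C8 (C8') ring arm, that is exo on the convex face, as in the beta-beta dimerisation and helped by the reversibility of alcohol addition to a free-phenol quinone methide, and with C8 and C8' both R this means 7S,7'S. The ring fusion can only be cis, and the R,R diol (unlike the meso isomer) is the one whose two closures fit a cis-fused bicycle. The step needs quinone methide formation instead of phenoxyl coupling, capture by oxygen instead of by the facing arene (aryltetralin closure) and no further oxidation of the new benzylic ether C-H; the C5 bromines block the ortho positions and deactivate the arenes, the neutral aprotic medium favours the hydroxyl nucleophile, and the oxidant is held at two equivalents.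

**Step 8**
Reactants: 17 (+)-5,5'-dibromopinoresinol
Product: 18 (+)-5,5'-dibromopinoresinol 4,4'-bis(benzyl ether)
Conditions: BnBr (2.5 equiv), K2CO3, DMF, rt
Reagents that add atoms: benzyl bromide, BrCc1ccccc1
Why: Williamson etherification of the two bromophenols with carbonate base, conditions under which the furofuran is inert.

**Step 9**
Reactants: 19 (2R,3R)-(+)-taxifolin
Product: 20 taxifolin B3,B4-O-(ethoxymethylene) cyclic orthoformate (a 2-ethoxy-1,3-benzodioxole; 3-, 5- and 7-OH free)
Conditions: HC(OEt)3 (excess), Amberlyst 15 (cat.), THF/toluene, reflux through 4 Å MS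
Reagents that add atoms: triethyl orthoformate, CCOC(OCC)OCC
Why: Acid-catalysed orthoester exchange, driven by removal of ethanol, in which only the catechol can form a five-membered cyclic orthoformate; this ties back both B-ring oxygens and masks the B4 oxygen, whose phenoxide would otherwise open the way to epimerisation at chromanone C2.

**Step 10**
Reactants: 20 taxifolin cyclic orthoformate
Product: 21 3,5,7-tris-O-(tert-butyldimethylsilyl) ether of 20
Conditions: TBSCl (4.5 equiv), imidazole, DMAP (cat.), DMF, rt to 40 °C
Reagents that add atoms: tert-butyldimethylsilyl chloride (TBSCl), CC(C)(C)[Si](C)(C)Cl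
Why: Imidazole-promoted silylation of the secondary alcohol and both phenols (the chelated 5-OH last, hence excess reagent and gentle warming) with a weak base that leaves C2, C3 and the acid-labile orthoformate alone and gives protecting groups without aryl C-H bonds.

**Step 11**
Reactants: 21 tris(silyl ether) orthoformate
Product: 22 B5 pinacolboronate of 21 (boron on the ring-B carbon next to the B4 oxygen)
Conditions: B2pin2 (1.0 equiv), [Ir(OMe)(cod)]2 (3 mol %), 4,4'-di-tert-butyl-2,2'-bipyridine (6 mol %), THF, 60 °C
Reagents that add atoms: bis(pinacolato)diboron (B2pin2), CC1(C)OB(B2OC(C)(C)C(C)(C)O2)OC1(C)C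
Why: Iridium-catalysed aromatic C-H borylation is sterically governed and favours the C-H ortho to a tied-back benzodioxole oxygen: B5 is the only such C-H with a free neighbour, whereas B2 and both ring-A C-H bonds are flanked on two sides and B6 lies next to the carbon that carries the chromanone.

**Step 12**
Reactants: 18 dibromopinoresinol bis(benzyl ether) (threefold excess, recovered); 22 B5 pinacolboronate
Product: 23 mono-coupled biaryl: 18 in which the bromine at C5 is replaced by carbon B5 of the protected flavanonol 21 (C5' bromine, both benzyl ethers, three silyl ethers and orthoformate retained)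
Conditions: Pd(OAc)2 (5 mol %), SPhos (10 mol %), K3PO4, toluene/H2O, 65 °C
Reagents that add atoms: none
Why: Suzuki-Miyaura coupling with a bulky dialkylbiarylphosphine suited to di-ortho-oxygenated biaryls; the two C-Br bonds of 18 are homotopic through its twofold axis, so only one mono-adduct can form and the excess of 18 suppresses a second coupling, while the orthoformate keeps the B4 oxygen masked under base.

**Step 13**
Reactants: 23 mono-coupled bromo biaryl
Product: 24 debenzylated and debrominated biaryl (both lignan phenols free, C5' now C-H; three silyl ethers and orthoformate retained)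
Conditions: H2 (1 atm), 10% Pd/C, Et3N (3 equiv), EtOAc/EtOH, rt
Reagents that add atoms: none
Why: Heterogeneous palladium-catalysed hydrogenolysis cleaves the two aryl benzyl ethers and reduces the aryl C-Br bond, the amine taking up HBr so that neither the furofuran benzylic ethers nor the orthoformate meet acid; amine-buffered hydrodebromination of bromopinoresinol-type phenols is known to spare the furofuran.

**Step 14**
Reactants: 24 tris(silyl ether) orthoformate biaryl
Product: 25 biaryl with free 3-, 5- and 7-OH and intact cyclic orthoformate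
Conditions: TBAF (Bu4NF)/AcOH (1:1, 4 equiv), THF, 0 °C to rt
Reagents that add atoms: none
Why: Fluoride cleavage of the two aryl and one alkyl silyl ether, buffered with acetic acid so that no phenoxide or enolate can open the flavanonol ring and scramble C2 or C3.

**Step 15**
Reactants: 25 orthoformate biaryl
Product: 27 target CNP0226398.1, via catechol monoformate 26 (not isolated)
Conditions: PPTS (cat.), THF/H2O, rt; then MeOH, 40 °C
Reagents that add atoms: none
Why: Orthoester hydrolysis under very mild acid catalysis gives the catechol monoformate, and this activated aryl formate should be cleaved by methanolysis, conditions too weak to ionise the benzylic ethers of the furofuran (which would epimerise C7) or to open the flavanonol.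

**Compound list**

1 | 5-bromovanillin | COc1cc(C=O)cc(Br)c1O | starting material
2 | 5-(3-bromo-4-hydroxy-5-methoxybenzylidene)-2,2-dimethyl-1,3-dioxane-4,6-dione | COc1cc(C=C2C(=O)OC(C)(C)OC2=O)cc(Br)c1O | intermediate
3 | 5-(3-bromo-4-hydroxy-5-methoxybenzyl)-2,2-dimethyl-1,3-dioxane-4,6-dione | COc1cc(CC2C(=O)OC(C)(C)OC2=O)cc(Br)c1O | intermediate
4 | 3-(3-bromo-4-hydroxy-5-methoxyphenyl)propanoic acid | COc1cc(CCC(=O)O)cc(Br)c1O | intermediate
5 | tert-butyldimethylsilyl 3-[3-bromo-4-(tert-butyldimethylsilyloxy)-5-methoxyphenyl]propanoate | COc1cc(CCC(=O)O[Si](C)(C)C(C)(C)C)cc(Br)c1O[Si](C)(C)C(C)(C)C | intermediate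
6 | 3-[3-bromo-4-(tert-butyldimethylsilyloxy)-5-methoxyphenyl]propanoic acid | COc1cc(CCC(=O)O)cc(Br)c1O[Si](C)(C)C(C)(C)C | intermediate
7 | (S)-4-benzyl-2-oxazolidinone | O=C1N[C@@H](Cc2ccccc2)CO1 | starting material
8 | mixed anhydride of 6 and pivalic acid | COc1cc(CCC(=O)OC(=O)C(C)(C)C)cc(Br)c1O[Si](C)(C)C(C)(C)C | intermediate
9 | (S)-4-benzyl-3-{3-[3-bromo-4-(tert-butyldimethylsilyloxy)-5-methoxyphenyl]propanoyl}-2-oxazolidinone | COc1cc(CCC(=O)N2[C@@H](Cc3ccccc3)COC2=O)cc(Br)c1O[Si](C)(C)C(C)(C)C | intermediate
10 | lithium (Z)-enolate of 9 | COc1cc(C/C=C(\O[Li])N2[C@@H](Cc3ccccc3)COC2=O)cc(Br)c1O[Si](C)(C)C(C)(C)C | intermediate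
11 | (2R,3R)-2,3-bis[3-bromo-4-(tert-butyldimethylsilyloxy)-5-methoxybenzyl]succinic bis-imide of (S)-4-benzyl-2-oxazolidinone | O=C([C@H](Cc1cc(OC)c(O[Si](C)(C)C(C)(C)C)c(Br)c1)[C@@H](Cc1cc(OC)c(O[Si](C)(C)C(C)(C)C)c(Br)c1)C(=O)N1[C@@H](Cc2ccccc2)COC1=O)N1[C@@H](Cc2ccccc2)COC1=O | intermediate
12 | (2R,3R)-2,3-bis[3-bromo-4-(tert-butyldimethylsilyloxy)-5-methoxybenzyl]butane-1,4-diol | OC[C@H](Cc1cc(OC)c(O[Si](C)(C)C(C)(C)C)c(Br)c1)[C@H](CO)Cc1cc(OC)c(O[Si](C)(C)C(C)(C)C)c(Br)c1 | intermediate
13 | (8R,8'R)-5,5'-dibromosecoisolariciresinol | OC[C@H](Cc1cc(OC)c(O)c(Br)c1)[C@H](CO)Cc1cc(OC)c(O)c(Br)c1 | intermediate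
14 | p-quinone methide from one phenol of 13 (exocyclic C7=C1, methide geometry undefined) | OC[C@H](Cc1cc(OC)c(O)c(Br)c1)[C@H](CO)C=C1C=C(OC)C(=O)C(Br)=C1 | intermediate
15 | (7S,8R,8'R)-5,5'-dibromolariciresinol | COc1cc([C@H]2OC[C@H](Cc3cc(OC)c(O)c(Br)c3)[C@@H]2CO)cc(Br)c1O | intermediate
16 | p-quinone methide of 15 at C7' (methide geometry undefined) | COc1cc([C@H]2OC[C@H](C=C3C=C(OC)C(=O)C(Br)=C3)[C@@H]2CO)cc(Br)c1O | intermediate
17 | (+)-(7S,7'S,8R,8'R)-5,5'-dibromopinoresinol | COc1cc([C@H]2OC[C@H]3[C@@H]2CO[C@@H]3c2cc(OC)c(O)c(Br)c2)cc(Br)c1O | intermediate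
18 | (+)-5,5'-dibromopinoresinol 4,4'-bis(benzyl ether) | COc1cc([C@H]2OC[C@H]3[C@@H]2CO[C@@H]3c2cc(OC)c(OCc4ccccc4)c(Br)c2)cc(Br)c1OCc1ccccc1 | intermediate
19 | (2R,3R)-(+)-taxifolin | Oc1ccc([C@H]2Oc3cc(O)cc(O)c3C(=O)[C@@H]2O)cc1O | starting material
20 | taxifolin B3,B4-cyclic ethyl orthoformate | CCOC1Oc2ccc([C@H]3Oc4cc(O)cc(O)c4C(=O)[C@@H]3O)cc2O1 | intermediate
21 | 3,5,7-tris-O-(tert-butyldimethylsilyl) ether of 20 | CCOC1Oc2ccc([C@H]3Oc4cc(O[Si](C)(C)C(C)(C)C)cc(O[Si](C)(C)C(C)(C)C)c4C(=O)[C@@H]3O[Si](C)(C)C(C)(C)C)cc2O1 | intermediate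
22 | B5 pinacolboronate of 21 | CCOC1Oc2cc([C@H]3Oc4cc(O[Si](C)(C)C(C)(C)C)cc(O[Si](C)(C)C(C)(C)C)c4C(=O)[C@@H]3O[Si](C)(C)C(C)(C)C)cc(B3OC(C)(C)C(C)(C)O3)c2O1 | intermediate
23 | protected mono-bromo biaryl (C5-B5 bond; benzyl ethers, silyl ethers and orthoformate in place) | COc1cc([C@H]2OC[C@H]3[C@@H]2CO[C@@H]3c2cc(OC)c(OCc3ccccc3)c(-c3cc([C@H]4Oc5cc(O[Si](C)(C)C(C)(C)C)cc(O[Si](C)(C)C(C)(C)C)c5C(=O)[C@@H]4O[Si](C)(C)C(C)(C)C)cc4OC(OCC)Oc34)c2)cc(Br)c1OCc1ccccc1 | intermediate
24 | biaryl with free lignan phenols, three silyl ethers and orthoformate | COc1cc([C@H]2OC[C@H]3[C@@H]2CO[C@@H]3c2cc(OC)c(O)c(-c3cc([C@H]4Oc5cc(O[Si](C)(C)C(C)(C)C)cc(O[Si](C)(C)C(C)(C)C)c5C(=O)[C@@H]4O[Si](C)(C)C(C)(C)C)cc4OC(OCC)Oc34)c2)ccc1O | intermediate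
25 | biaryl with the orthoformate as the only protecting group | COc1cc([C@H]2OC[C@H]3[C@@H]2CO[C@@H]3c2cc(OC)c(O)c(-c3cc([C@H]4Oc5cc(O)cc(O)c5C(=O)[C@@H]4O)cc4OC(OCC)Oc34)c2)ccc1O | intermediate
26 | catechol monoformate of the target (drawn as the B3 formate; the B4 formate would react on in the same way) | COc1cc([C@H]2OC[C@H]3[C@@H]2CO[C@@H]3c2cc(OC)c(O)c(-c3cc([C@H]4Oc5cc(O)cc(O)c5C(=O)[C@@H]4O)cc(OC=O)c3O)c2)ccc1O | intermediate
27 | CNP0226398.1 | COc1cc([C@H]2OC[C@H]3[C@@H]2CO[C@@H]3c2cc(OC)c(O)c(-c3cc([C@H]4Oc5cc(O)cc(O)c5C(=O)[C@@H]4O)cc(O)c3O)c2)ccc1O | target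

**Step count and risks**

Total step count: 15 (steps 1-8 on the lignan branch, steps 9-11 on the flavanonol branch, steps 12-15 after convergence).
Longest linear sequence: 12 steps (1-8, then 12-15, from 5-bromovanillin).

Steps most likely to fail:

Step 7 (the step that carries the label of a proposed new method). The oxidation may stop at the phenoxyl stage and lead to oxygen-carbon coupled oligomers. The quinone methide may be captured by the facing arene or by adventitious water instead of the hydroxyl. The second ring may close with its aryl group endo, or the product may be oxidised further at a benzylic ether C-H. The fallback uses known chemistry, sets out from 1 and returns at 17. Wittig olefination of 1 with ethyl (triphenylphosphoranylidene)acetate should give ethyl (E)-5-bromoferulate F1. Reduction with i-Bu2AlH in toluene at low temperature should give (E)-5-bromoconiferyl alcohol F2. One-electron oxidation with FeCl3 in aqueous acetone should then give racemic 5,5'-dibromopinoresinol F3, by beta-beta radical coupling and collapse of the bis-quinone methide through the same two oxa-conjugate additions, the bromine again closing the beta-5 and 5-5 channels. Separation of the enantiomers on a chiral stationary phase would deliver 17. This fallback gives up the auxiliary-based control of C8 and C8' and costs half of the material.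

Step 12. The ortho-oxygenated boronate may protodeboronate, and transmetalation at the doubly ortho-oxygenated site may be slow. A second coupling may occur at the other bromide. The base may strip phenolic silyl groups and then open the chromanone ring. The fallback is a base-free coupling with reversed polarity; it sets out from 18 and 22 and returns at 23. Ipso-iododeboronation of 22 with N-iodosuccinimide in MeCN should give the B5 iodide F4. A single bromine-lithium exchange on 18 (n-BuLi, 1 equiv, THF, -78 °C) should give the mono-aryllithium F5, which is transmetalated with ZnCl2 to the arylzinc chloride F6. Negishi coupling of F6 with F4 (Pd(OAc)2, SPhos, THF, rt) should then give 23, the C-I bond reacting ahead of the remaining C-Br bond.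

Step 13. The furofuran may be opened by hydrogenolysis at its benzylic C-O bonds, debenzylation may stay incomplete in the presence of the amine, or the chromanone carbonyl may be reduced. The fallback avoids hydrogenolysis altogether; it sets out from 17 and returns at 25. Silylation of 17 (TBSCl, imidazole, DMF) should give 5,5'-dibromopinoresinol bis(tert-butyldimethylsilyl ether) F7. Suzuki-Miyaura mono-coupling with 22 under the conditions of step 12 should give the penta-silylated bromo biaryl F8. Radical hydrodebromination with (Me3Si)3SiH and AIBN in toluene at 80 °C should give the debrominated penta-silyl biaryl F9. Acetic acid-buffered TBAF then removes all five silyl groups and gives 25.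

**Further compounds**

F1 | step 7 | ethyl (E)-5-bromoferulate | CCOC(=O)/C=C/c1cc(OC)c(O)c(Br)c1
F2 | step 7 | (E)-5-bromoconiferyl alcohol | OC/C=C/c1cc(OC)c(O)c(Br)c1
F3 | step 7 | racemic 5,5'-dibromopinoresinol (both enantiomers) | COc1cc([C@H]2OC[C@H]3[C@@H]2CO[C@@H]3c2cc(OC)c(O)c(Br)c2)cc(Br)c1O.COc1cc([C@@H]2OC[C@@H]3[C@H]2CO[C@H]3c2cc(OC)c(O)c(Br)c2)cc(Br)c1O
F4 | step 12 | B5 iodide of the protected flavanonol 21 | CCOC1Oc2cc([C@H]3Oc4cc(O[Si](C)(C)C(C)(C)C)cc(O[Si](C)(C)C(C)(C)C)c4C(=O)[C@@H]3O[Si](C)(C)C(C)(C)C)cc(I)c2O1
F5 | step 12 | mono-aryllithium from 18 | COc1cc([C@H]2OC[C@H]3[C@@H]2CO[C@@H]3c2cc(OC)c(OCc4ccccc4)c([Li])c2)cc(Br)c1OCc1ccccc1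
F6 | step 12 | arylzinc chloride from 18 | COc1cc([C@H]2OC[C@H]3[C@@H]2CO[C@@H]3c2cc(OC)c(OCc4ccccc4)c([Zn]Cl)c2)cc(Br)c1OCc1ccccc1
F7 | step 13 | 5,5'-dibromopinoresinol bis(tert-butyldimethylsilyl ether) | COc1cc([C@H]2OC[C@H]3[C@@H]2CO[C@@H]3c2cc(OC)c(O[Si](C)(C)C(C)(C)C)c(Br)c2)cc(Br)c1O[Si](C)(C)C(C)(C)C
F8 | step 13 | penta-silylated bromo biaryl | COc1cc([C@H]2OC[C@H]3[C@@H]2CO[C@@H]3c2cc(OC)c(O[Si](C)(C)C(C)(C)C)c(-c3cc([C@H]4Oc5cc(O[Si](C)(C)C(C)(C)C)cc(O[Si](C)(C)C(C)(C)C)c5C(=O)[C@@H]4O[Si](C)(C)C(C)(C)C)cc4OC(OCC)Oc34)c2)cc(Br)c1O[Si](C)(C)C(C)(C)C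
F9 | step 13 | debrominated penta-silyl biaryl | COc1cc([C@H]2OC[C@H]3[C@@H]2CO[C@@H]3c2cc(OC)c(O[Si](C)(C)C(C)(C)C)c(-c3cc([C@H]4Oc5cc(O[Si](C)(C)C(C)(C)C)cc(O[Si](C)(C)C(C)(C)C)c5C(=O)[C@@H]4O[Si](C)(C)C(C)(C)C)cc4OC(OCC)Oc34)c2)ccc1O[Si](C)(C)C(C)(C)C
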